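**Retrosynthetic overview**

1. The strategy rests on ring C (nine-membered, C8–C16): it holds one alkene-carbon-to-methylene bond, C9–C10, and C10–C11–N12 is what hydroboration of an N-vinyl group gives. Ring C is therefore closed last, at C9–C10, by intramolecular B-alkyl Suzuki coupling of a C9 vinyl iodide (iodine cis to C16).
2. The vinyl iodide, ring B (bond C16–C8) and the quaternary centre C16 come together from gold-catalysed 5-exo cyclisation of a silyl enol ether onto an iodoalkyne.
3. The enol ether comes from (R)-5-methylcyclohex-2-enone: α-iodination and B-alkyl Suzuki coupling attach the C13–C15 arm, then copper-catalysed butynyl addition anti to the methyl group makes C5–C6.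
4. The C3 methyl stereocentre, having set C5, is oxidised out (enone) and rebuilt as the cis C1/C3 diol by Luche reduction, hydroxyl-directed epoxidation and hydride opening. After ring closure come C7 allylic oxidation, Boc removal and N-methylation.
5. Ring order: A (purchased) → B (step 5) → C (step 14).

Key step: step 14

Remark on the chemistry: atoms keep the numbers they have along the target SMILES (C1 CHOAc, C2, C3 C(Me)OAc, C4, C5 ring-fusion CH, C6, C7 C=O, C8=C9, C10, C11, N12, C13–C15, C16 quaternary); β is the face of ring A that carries C6 and C8, α the opposite face.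
Assumption: the two acetates of the target are installed before ring C is closed and serve as the hydroxyl protection from then on; 1, 3, 6 and 18 are taken as catalogue compounds.

**Route**

Step 1
Reactants: 1 (R)-5-methylcyclohex-2-en-1-one
Product: 2 (R)-2-iodo-5-methylcyclohex-2-en-1-one
Conditions: I2, pyridine, CH2Cl2, 0 °C → rt
Reagents that add atoms: iodine, II
Why: Pyridine-mediated addition–iodination–elimination (Johnson α-iodination of an enone) should place iodine on C16 without touching the C3 stereocentre.

Step 2
Reactants: 2 (R)-2-iodo-5-methylcyclohex-2-en-1-one; 3 allyloxy(tert-butyl)dimethylsilane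
Product: 5 (R)-2-[3-(tert-butyldimethylsilyloxy)propyl]-5-methylcyclohex-2-en-1-one, via alkylborane 4 (not isolated)
Conditions: 3, 9-BBN, THF, rt; then 2, PdCl2(dppf) (5 mol%), AsPh3, Cs2CO3, DMF/H2O, rt
Reagents that add atoms: none
Why: Anti-Markovnikov hydroboration of the allyl ether followed by B-alkyl Suzuki–Miyaura coupling with the α-iodoenone, a well-behaved electrophile under these conditions, should attach the C13–C15 arm to C16.

Step 3
Reactants: 5 (R)-2-[3-(tert-butyldimethylsilyloxy)propyl]-5-methylcyclohex-2-en-1-one; 6 (4-bromobut-1-yn-1-yl)trimethylsilane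
Product: 8 tert-butyl({(3R,5R)-2-[3-(tert-butyldimethylsilyloxy)propyl]-5-methyl-3-[4-(trimethylsilyl)but-3-yn-1-yl]cyclohex-1-en-1-yl}oxy)dimethylsilane, via Grignard reagent 7 (not isolated)
Conditions: 6, Mg, THF, rt; CuBr·SMe2 (15 mol%), THF, −78 °C, add 5, → −40 °C; then TBSOTf, Et3N, HMPA, −78 → 0 °C
Reagents that add atoms: tert-butyldimethylsilyl trifluoromethanesulfonate, CC(C)(C)[Si](C)(C)OS(=O)(=O)C(F)(F)F
Why: Copper-catalysed conjugate addition of the Grignard reagent should occur by axial approach anti to the C3 methyl group (sets C5, butynyl arm β), and O-silylation of the resulting magnesium enolate fixes the C1=C16 enol ether regiospecifically.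

Step 4
Reactants: 8 the silyl enol ether of step 3
Product: 9 tert-butyl({(3R,5R)-2-[3-(tert-butyldimethylsilyloxy)propyl]-3-(4-iodobut-3-yn-1-yl)-5-methylcyclohex-1-en-1-yl}oxy)dimethylsilane
Conditions: NIS, AgNO3 (20 mol%), DMF, 0 °C → rt, dark
Reagents that add atoms: N-iodosuccinimide, O=C1CCC(=O)N1I
Why: Silver-catalysed desilylative iodination of the alkynylsilane (silver acetylide trapped by NIS) should be faster than attack of NIS on the hindered tetrasubstituted tert-butyldimethylsilyl enol ether.

Step 5
Reactants: 9 the iodoalkyne silyl enol ether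
Product: 10 cis-fused ring A/B ketone: C1 ketone, 3α-methyl, 5α-H, 16α-[3-(tert-butyldimethylsilyloxy)propyl], (Z)-iodomethylidene at C8 (iodine cis to C16)
Conditions: AuCl(PPh3) (10 mol%), AgBF4 (10 mol%), CH2Cl2/MeOH (10:1), 40 °C
Reagents that add atoms: none
Why: Cationic gold activates the iodoalkyne for 5-exo-dig attack of enol ether carbon C16 on C8 anti to gold (Conia-ene-type carbocyclisation), protodeauration with retention leaves iodine cis to C16, and the tether from C5 can reach only the face of C16 syn to C6, so the ring fusion is cis and C16 is set by C5.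

Step 6
Reactants: 10 the bicyclic ketone
Product: 11 enone: C1 ketone conjugated with C2=C3 (3-methyl), otherwise as 10
Conditions: IBX, DMSO/fluorobenzene, 70 °C
Reagents that add atoms: none
Why: IBX dehydrogenation of the ketone can go only toward C2–C3 because C16 is quaternary, and it removes the C3 stereocentre that has done its work.

Step 7
Reactants: 11 the enone
Product: 12 allylic alcohol: 1β-hydroxy, C2=C3(Me), otherwise as 11
Conditions: NaBH4, CeCl3·7H2O, MeOH, −78 → −20 °C
Reagents that add atoms: none
Why: Luche 1,2-reduction should deliver hydride axially to the α face of C1, anti to the pseudoaxial C16–C8 bond and away from the iodomethylidene group, giving the β (pseudoequatorial) alcohol.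

Step 8
Reactants: 12 the allylic alcohol
Product: 13 epoxy alcohol: 1β-hydroxy-2β,3β-epoxy-3α-methyl, otherwise as 12
Conditions: VO(acac)2 (5 mol%), t-BuOOH, CH2Cl2, 0 °C → rt
Reagents that add atoms: tert-butyl hydroperoxide, CC(C)(C)OO
Why: Vanadium-catalysed hydroxyl-directed epoxidation (Sharpless–Michaelson) delivers oxygen to C2=C3 on the face of the C1 hydroxyl, fixing the C3–O bond β, and leaves the electron-poor iodoalkene alone.

Step 9
Reactants: 13 the epoxy alcohol
Product: 14 diol: 1β,3β-dihydroxy-3α-methyl, vinyl iodide and silyloxypropyl arm unchanged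
Conditions: LiEt3BH, THF, 0 °C → rt; aq. NH4Cl
Reagents that add atoms: none
Why: SN2 hydride opening of the trisubstituted epoxide by the bulky borohydride should occur at the secondary carbon C2 with the C3–O bond untouched, giving the cis-1,3-diol, while vinyl iodide and silyl ether are inert to this reagent.

Step 10
Reactants: 14 the diol
Product: 15 diacetate: 1β,3β-diacetoxy-3α-methyl, vinyl iodide and silyloxypropyl arm unchanged
Conditions: Ac2O, DMAP, Et3N, CH2Cl2, rt → 40 °C
Reagents that add atoms: acetic anhydride, CC(=O)OC(C)=O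
Why: DMAP-catalysed acylation (Steglich-type) with excess anhydride should esterify both the hindered secondary and the equatorial tertiary hydroxyl.

Step 11
Reactants: 15 the diacetate silyl ether
Product: 16 diacetate with a free 3-hydroxypropyl arm on C16
Conditions: HF·pyridine, pyridine, THF, 0 °C → rt
Reagents that add atoms: none
Why: Buffered fluoride cleavage of the primary silyl ether should leave the acetates and the vinyl iodide untouched.

Step 12
Reactants: 16 the primary alcohol
Product: 17 diacetate with a 3-iodopropyl arm on C16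
Conditions: I2, PPh3, imidazole, CH2Cl2, 0 °C
Reagents that add atoms: iodine, II
Why: Appel-type iodination (Garegg–Samuelsson conditions) converts the unhindered primary alcohol by SN2 displacement of its oxyphosphonium.

Step 13
Reactants: 17 the primary iodide; 18 tert-butyl N-ethenylcarbamate (tert-butyl N-vinylcarbamate)
Product: 19 vinyl iodide carrying the N-Boc-N-vinyl-3-aminopropyl arm on C16 (1β,3β-diacetate; iodine cis to C16)
Conditions: 18, NaH, DMF, 0 °C; then 17, 0 °C → rt
Reagents that add atoms: none
Why: SN2 N-alkylation of the preformed sodium carbamate with the primary iodide should be clean because this weakly basic anion does not attack the hindered acetates and the iodoalkene carbon C8 carries no hydrogen for elimination.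

Step 14
Reactants: 19 the N-vinyl carbamate vinyl iodide
Product: 21 tricyclic N-Boc carbamate with ring C closed (C7 methylene, C8=C9 with C10 cis to C16, 1β,3β-diacetate), via alkylborane 20 (not isolated)
Conditions: 9-BBN, THF, rt; then syringe-pump addition to PdCl2(dppf) (20 mol%), AsPh3, Cs2CO3, DMF/THF/H2O, 50 °C, final 2 mM
Reagents that add atoms: none
Why: 9-BBN adds across the N-vinyl group with boron on the terminal carbon C10 (nitrogen and sterics both direct it there) while the iodoalkene and esters are left alone; zerovalent palladium formed from PdCl2(dppf) then inserts into the C9–I bond, the base-activated borate transfers its primary alkyl group, and reductive elimination forms C9–C10. The closest known reaction type is the intramolecular B-alkyl Suzuki–Miyaura macrocyclisation, combined with the use of hydroborated vinyl carbamates as 2-aminoethyl donors. Ring C (nine-membered) is closed through this single sp2–sp3 bond by reductive elimination from a ten-membered palladacycle. No stereocentre is created, and oxidative addition and reductive elimination proceed with retention, so the geometry fixed in step 5 becomes the cis ring alkene. The step needs cyclisation to beat oligomerisation and β-hydride elimination, which slow addition at high dilution, the wide-bite-angle dppf ligand and the placement of iodine on the same side of the alkene as the C16 arm should secure.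

Step 15
Reactants: 21 the tricyclic carbamate
Product: 22 C7 allylic alcohol of 21 (either C7 epimer)
Conditions: SeO2 (0.5 equiv), t-BuOOH, CH2Cl2, rt
Reagents that add atoms: selenium dioxide, O=[Se]=O (oxygen carrier); tert-butyl hydroperoxide, CC(C)(C)OO (terminal oxidant)
Why: The ene reaction and [2,3]-sigmatropic shift of the Riley oxidation take the allylic CH2 on the more substituted alkene carbon C8, which is C7 because C16 has no hydrogen, and return the double bond to C8=C9 as the cis-cyclononene; the C7 configuration is of no consequence.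

Step 16
Reactants: 22 the allylic alcohol
Product: 23 N-Boc enone (C7 ketone conjugated with C8=C9)
Conditions: Dess–Martin periodinane, NaHCO3, CH2Cl2, rt
Reagents that add atoms: none
Why: Dess–Martin oxidation of the allylic alcohol under buffered conditions should give the enone without affecting the carbamate or the acetates.

Step 17
Reactants: 23 the N-Boc enone
Product: 25 target CNP0386920.1, via secondary amine 24 (not isolated)
Conditions: TFA, CH2Cl2, 0 °C; concentrate; then aq. HCHO, NaBH(OAc)3, Et3N, 1,2-dichloroethane, rt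
Reagents that add atoms: formaldehyde, C=O
Why: Acidolysis of the Boc group followed by reductive amination with formaldehyde (Borch-type, with a borohydride that reduces neither the enone nor the esters) should install the N-methyl group.

**Compound list**

1 | (R)-5-methylcyclohex-2-en-1-one | O=C1C[C@H](C)CC=C1 | starting material
2 | (R)-2-iodo-5-methylcyclohex-2-en-1-one | O=C1C[C@H](C)CC=C1I | intermediate
3 | allyloxy(tert-butyl)dimethylsilane | C=CCO[Si](C)(C)C(C)(C)C | starting material
4 | 9-[3-(tert-butyldimethylsilyloxy)propyl]-9-borabicyclo[3.3.1]nonane | CC(C)(C)[Si](C)(C)OCCCB1C2CCCC1CCC2 | intermediate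
5 | (R)-2-[3-(tert-butyldimethylsilyloxy)propyl]-5-methylcyclohex-2-en-1-one | O=C1C[C@H](C)CC=C1CCCO[Si](C)(C)C(C)(C)C | intermediate
6 | (4-bromobut-1-yn-1-yl)trimethylsilane | C[Si](C)(C)C#CCCBr | starting material
7 | [4-(trimethylsilyl)but-3-yn-1-yl]magnesium bromide | C[Si](C)(C)C#CCC[Mg]Br | intermediate
8 | tert-butyl({(3R,5R)-2-[3-(tert-butyldimethylsilyloxy)propyl]-5-methyl-3-[4-(trimethylsilyl)but-3-yn-1-yl]cyclohex-1-en-1-yl}oxy)dimethylsilane | CC(C)(C)[Si](C)(C)OC1=C(CCCO[Si](C)(C)C(C)(C)C)[C@H](CCC#C[Si](C)(C)C)C[C@@H](C)C1 | intermediate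
9 | tert-butyl({(3R,5R)-2-[3-(tert-butyldimethylsilyloxy)propyl]-3-(4-iodobut-3-yn-1-yl)-5-methylcyclohex-1-en-1-yl}oxy)dimethylsilane | CC(C)(C)[Si](C)(C)OC1=C(CCCO[Si](C)(C)C(C)(C)C)[C@H](CCC#CI)C[C@@H](C)C1 | intermediate
10 | cis-fused ring A/B ketone: C1 ketone, 3α-methyl, 5α-H, 16α-[3-(tert-butyldimethylsilyloxy)propyl], (Z)-iodomethylidene at C8 | O=C1C[C@H](C)C[C@H]2CC/C(=C/I)[C@]21CCCO[Si](C)(C)C(C)(C)C | intermediate
11 | enone: C1 ketone, C2=C3(Me), otherwise as 10 | O=C1C=C(C)C[C@H]2CC/C(=C/I)[C@]21CCCO[Si](C)(C)C(C)(C)C | intermediate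
12 | allylic alcohol: 1β-hydroxy, C2=C3(Me) | O[C@H]1C=C(C)C[C@H]2CC/C(=C/I)[C@]21CCCO[Si](C)(C)C(C)(C)C | intermediate
13 | epoxy alcohol: 1β-hydroxy-2β,3β-epoxy-3α-methyl | O[C@H]1[C@H]2O[C@@]2(C)C[C@H]3CC/C(=C/I)[C@]31CCCO[Si](C)(C)C(C)(C)C | intermediate
14 | diol: 1β,3β-dihydroxy-3α-methyl, silyloxypropyl arm | O[C@H]1C[C@@](C)(O)C[C@H]2CC/C(=C/I)[C@]21CCCO[Si](C)(C)C(C)(C)C | intermediate
15 | diacetate: 1β,3β-diacetoxy-3α-methyl, silyloxypropyl arm | CC(=O)O[C@H]1C[C@@](C)(OC(C)=O)C[C@H]2CC/C(=C/I)[C@]21CCCO[Si](C)(C)C(C)(C)C | intermediate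
16 | diacetate with 3-hydroxypropyl arm | CC(=O)O[C@H]1C[C@@](C)(OC(C)=O)C[C@H]2CC/C(=C/I)[C@]21CCCO | intermediate
17 | diacetate with 3-iodopropyl arm | CC(=O)O[C@H]1C[C@@](C)(OC(C)=O)C[C@H]2CC/C(=C/I)[C@]21CCCI | intermediate
18 | tert-butyl N-ethenylcarbamate (tert-butyl N-vinylcarbamate) | C=CNC(=O)OC(C)(C)C | starting material
19 | vinyl iodide with N-Boc-N-vinyl-3-aminopropyl arm (key precursor) | CC(=O)O[C@H]1C[C@@](C)(OC(C)=O)C[C@H]2CC/C(=C/I)[C@]21CCCN(C=C)C(=O)OC(C)(C)C | intermediate
20 | 9-BBN adduct of 19 (boron on C10) | CC(=O)O[C@H]1C[C@@](C)(OC(C)=O)C[C@H]2CC/C(=C/I)[C@]21CCCN(CCB3C4CCCC3CCC4)C(=O)OC(C)(C)C | intermediate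
21 | tricyclic N-Boc carbamate, ring C closed, C7 methylene, C10 cis to C16 | CC(=O)O[C@H]1C[C@@](C)(OC(C)=O)C[C@H]2CC/C3=C/CCN(C(=O)OC(C)(C)C)CCC[C@@]321 | intermediate
22 | C7 allylic alcohol of 21 (either C7 epimer) | CC(=O)O[C@H]1C[C@@](C)(OC(C)=O)C[C@H]2CC(O)/C3=C/CCN(C(=O)OC(C)(C)C)CCC[C@@]321 | intermediate
23 | N-Boc enone (C7 ketone) | CC(=O)O[C@H]1C[C@@](C)(OC(C)=O)C[C@H]2CC(=O)/C3=C/CCN(C(=O)OC(C)(C)C)CCC[C@@]321 | intermediate
24 | secondary amine enone (N12–H) | CC(=O)O[C@H]1C[C@@](C)(OC(C)=O)C[C@H]2CC(=O)/C3=C/CCNCCC[C@@]321 | intermediate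
25 | CNP0386920.1: 1β,3β-diacetoxy-3α-methyl-N-methyl tricyclic enone (1S,3S,5S,16S in the numbering used here; C10 cis to C16) | CC(=O)O[C@H]1C[C@@](C)(OC(C)=O)C[C@H]2CC(=O)/C3=C/CCN(C)CCC[C@@]321 | target

**Step count**

Total: 17 steps. Longest linear sequence: 17 steps (1 → 25).

**Steps most likely to fail**

Step 14. Intermolecular coupling, protodeboronation or β-hydride elimination of the alkylpalladium may outrun the strained nine-membered closure. The fallback sets out from 15 and comes back at 21, making the two bonds of ring C in the opposite order. Carbamate 18 is hydroborated with 9-BBN to tert-butyl N-[2-(9-borabicyclo[3.3.1]nonan-9-yl)ethyl]carbamate F1. F1 is coupled intermolecularly with vinyl iodide 15 (PdCl2(dppf), AsPh3, Cs2CO3, DMF/THF/H2O) to give the open-chain alkene carbamate F2, with C9–C10 in place and C10 cis to C16. HF·pyridine frees the primary alcohol F3, and I2/PPh3/imidazole gives the primary iodide F4. NaH in DMF at high dilution then closes ring C by intramolecular N-alkylation (N12–C13) to give 21.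

Step 5. The crowded tetrasubstituted enol ether may lose its silyl group by protodesilylation, or close in the 6-endo mode, faster than it undergoes the 5-exo attack. The fallback sets out from 1 and comes back at 10, forming the quaternary centre after ring B instead of during its closure. Enone 1 takes up Grignard reagent 7 (CuBr·SMe2 cat.; then TBSOTf) to give the trisubstituted enol ether F5. NIS/AgNO3 converts it into the iodoalkyne F6. The same gold catalyst closes ring B on this less hindered enol ether to give the C16–H cis-hydrindanone F7. KOt-Bu and allyl iodide alkylate the extended enolate at C16 on the face anti to C6, giving the cis-fused 16α-allyl ketone F8. 9-BBN then NaBO3 turns the allyl group into the 3-hydroxypropyl ketone F9, and TBSCl/imidazole returns 10.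

Step 8. The vanadium-bound peroxide may be kept off the β face by the pseudoaxial C8 and its iodine, so that conversion stalls or epoxidation drifts to the α face. The fallback sets out from 12 and comes back at 13, relying on steric rather than directed control. NBS in aqueous THF forms the bromonium ion on the open α face and water opens it at the tertiary carbon C3 from the β face, giving the 2α-bromo-1β,3β-diol F10. K2CO3 in MeOH closes the C3 alkoxide onto C2 with loss of bromide to give the same β-epoxide 13.

**Further compounds**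

F1 | step 14 | tert-butyl N-[2-(9-borabicyclo[3.3.1]nonan-9-yl)ethyl]carbamate | CC(C)(C)OC(=O)NCCB1C2CCCC1CCC2
F2 | step 14 | open-chain alkene carbamate (C9–C10 formed, N–H, silyloxypropyl arm, diacetate) | CC(=O)O[C@H]1C[C@@](C)(OC(C)=O)C[C@H]2CC/C(=C/CCNC(=O)OC(C)(C)C)[C@]21CCCO[Si](C)(C)C(C)(C)C
F3 | step 14 | primary alcohol of F2 | CC(=O)O[C@H]1C[C@@](C)(OC(C)=O)C[C@H]2CC/C(=C/CCNC(=O)OC(C)(C)C)[C@]21CCCO
F4 | step 14 | primary iodide of F3 | CC(=O)O[C@H]1C[C@@](C)(OC(C)=O)C[C@H]2CC/C(=C/CCNC(=O)OC(C)(C)C)[C@]21CCCI
F5 | step 5 | trisubstituted silyl enol ether from 1 (butynyl trans to methyl, no C16 arm) | CC(C)(C)[Si](C)(C)OC1=C[C@H](CCC#C[Si](C)(C)C)C[C@@H](C)C1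
F6 | step 5 | iodoalkyne of F5 | CC(C)(C)[Si](C)(C)OC1=C[C@H](CCC#CI)C[C@@H](C)C1
F7 | step 5 | C16–H cis-hydrindanone with (Z)-iodomethylidene | O=C1C[C@H](C)C[C@H]2CC/C(=C/I)[C@H]21
F8 | step 5 | 16α-allyl ketone | O=C1C[C@H](C)C[C@H]2CC/C(=C/I)[C@]21CC=C
F9 | step 5 | 16α-(3-hydroxypropyl) ketone | O=C1C[C@H](C)C[C@H]2CC/C(=C/I)[C@]21CCCO
F10 | step 8 | 2α-bromo-1β,3β-diol (bromohydrin of 12) | O[C@H]1[C@H](Br)[C@@](C)(O)C[C@H]2CC/C(=C/I)[C@]21CCCO[Si](C)(C)C(C)(C)C
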